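**Plan**

1. Retrosynthesis: the 1(15)-en-2-one is traced back to a C2 carbinol with an isopropenyl group on C1, the retron of a γ-selective allyl-metal addition. The 14-membered carbocycle C1–C14 is therefore cut at C1–C2 with the oxirane kept, and the chain is cut again at C9–C10.
2. These two cuts give two monoterpenes. C10–C17 and the C12 methyl map onto (R)-linalool (carbinol carbon = C12, prenyl group = C14/C1/C15–C17). C2–C9 and the C4 and C8 methyls map onto geraniol.
3. Forward: each terpene is oxidised at its (E)-methyl group. The fragments are joined at C9–C10 by a catalytic asymmetric alkylzinc addition to the geraniol-derived enal. The 14-membered ring is closed last, at C1–C2, by an intramolecular Nozaki–Hiyama allylation of the epoxy aldehyde, followed by oxidation at C2, conjugation of the alkene and desilylation.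
4. Stereochemistry: C12 comes from (R)-linalool (chiral pool), C3/C4 from Sharpless epoxidation of geraniol, C9 from the chiral titanium catalyst, and 7E from the E-selective SeO2 oxidation of the geranyl unit. The C1/C2 centres formed in the ring closure are both erased later, so the cyclisation needs no stereocontrol.
5. Enabling feature: the cross-conjugated array C15=C1–C2(=O)–C3/C4-oxirane, with an exocyclic isopropylidene on ring carbon C1 next to the ring ketone C2, inside a ring that is otherwise an unbranched chain of two head-to-tail isoprenoid halves.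

Key step: step 15

Remark: cembrane numbering is used for atoms (ring carbons C1–C14; C15 is the isopropylidene carbon on C1, with C16/C17; C2 ketone; C3/C4 oxirane; C7=C8; C9 carbinol; C12 acetoxy carbon). In this numbering the target is (3R,4S,7E,9R,12R). Commercial (R)-(−)-linalool of high enantiomeric purity is assumed.

**Route**

Step 1
Reactants: 1 (R)-(−)-linalool
Product: 2 (R)-linalyl acetate
Conditions: Ac2O, Et3N, DMAP (cat.), CH2Cl2, rt
Reagents that add atoms: acetic anhydride, CC(=O)OC(C)=O
Why: DMAP-catalysed acyl transfer (Steglich-type acetylation) esterifies the hindered tertiary alcohol at oxygen without touching the C–O bond, so the (R)-centre of linalool is carried unchanged into what becomes C12.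

Step 2
Reactants: 2 (R)-linalyl acetate
Product: 3 (2E,6R)-6-acetoxy-2,6-dimethylocta-2,7-dien-1-ol
Conditions: SeO2 (cat.), t-BuOOH, salicylic acid (cat.), CH2Cl2, rt
Reagents that add atoms: tert-butyl hydroperoxide, CC(C)(C)OO (terminal oxidant; the oxygen is passed on by catalytic SeO2, O=[Se]=O)
Why: The SeO2/t-BuOOH allylic oxidation (ene reaction followed by [2,3]-sigmatropic shift) should functionalise the electron-rich trisubstituted alkene at its (E)-methyl group, because the vinyl group has no allylic hydrogen, and no stereocentre is created.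

Step 3
Reactants: 3 (2E,6R)-6-acetoxy-2,6-dimethylocta-2,7-dien-1-ol
Product: 4 (3R,6E)-8-(tert-butyldimethylsilyloxy)-3,7-dimethylocta-1,6-dien-3-yl acetate
Conditions: TBSCl, imidazole, DMF, 0 °C to rt
Reagents that add atoms: tert-butyldimethylsilyl chloride, CC(C)(C)[Si](C)(C)Cl
Why: Silyl ether formation on the primary allylic alcohol masks the future C16 hydroxyl through the organometallic steps.

Step 4
Reactants: 4 (3R,6E)-8-(tert-butyldimethylsilyloxy)-3,7-dimethylocta-1,6-dien-3-yl acetate
Product: 6 (3R,6E)-8-(tert-butyldimethylsilyloxy)-1-hydroxy-3,7-dimethyloct-6-en-3-yl acetate, via B-alkyl-9-BBN adduct 5 (not isolated)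
Conditions: 9-BBN, THF, 0 °C to rt; then 30% H2O2, pH 7 phosphate buffer, 0 °C to rt
Reagents that add atoms: 9-borabicyclo[3.3.1]nonane, C1CCC2CCCC1B2 (its boron and bicycle are present in 5 only); hydrogen peroxide, OO (oxygen of 6)
Why: Hydroboration–oxidation with the bulky 9-BBN should take the monosubstituted alkene over the trisubstituted one and place boron on the terminal carbon (anti-Markovnikov, reinforced by the neighbouring quaternary carbon), and the neutral peroxide oxidation is chosen so that the tertiary acetate neither hydrolyses nor migrates to the new primary hydroxyl.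

Step 5
Reactants: 6 (3R,6E)-8-(tert-butyldimethylsilyloxy)-1-hydroxy-3,7-dimethyloct-6-en-3-yl acetate
Product: 7 (3R,6E)-8-(tert-butyldimethylsilyloxy)-1-iodo-3,7-dimethyloct-6-en-3-yl acetate
Conditions: I2, PPh3, imidazole, CH2Cl2, 0 °C
Reagents that add atoms: iodine, II
Why: Appel-type iodination converts the primary alcohol by SN2 displacement of the alkoxyphosphonium ion under nearly neutral conditions that the acetate and the silyl ether tolerate.

Step 6
Reactants: 8 geraniol
Product: 9 (2S,3S)-2,3-epoxygeraniol
Conditions: Ti(OiPr)4 (cat.), L-(+)-diethyl tartrate (cat.), t-BuOOH, 4 Å MS, CH2Cl2, −20 °C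
Reagents that add atoms: tert-butyl hydroperoxide, CC(C)(C)OO
Why: Sharpless asymmetric epoxidation is directed by the allylic hydroxyl to the 2,3-alkene only, and the L-(+)-tartrate–titanium catalyst selects the enantioface that gives the (2S,3S)-oxirane, the trans relation of the chain carbons following from the (E)-alkene.

Step 7
Reactants: 9 (2S,3S)-2,3-epoxygeraniol
Product: 10 (2S,3S)-2,3-epoxygeranyl tert-butyldimethylsilyl ether
Conditions: TBSCl, imidazole, CH2Cl2, 0 °C to rt
Reagents that add atoms: tert-butyldimethylsilyl chloride, CC(C)(C)[Si](C)(C)Cl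
Why: Silyl ether formation protects the epoxy alcohol and removes the risk of Payne rearrangement in later steps.

Step 8
Reactants: 10 (2S,3S)-2,3-epoxygeranyl tert-butyldimethylsilyl ether
Product: 11 (2S,3S,6E)-8-hydroxy-2,3-epoxygeranyl tert-butyldimethylsilyl ether
Conditions: SeO2 (cat.), t-BuOOH, CH2Cl2, 0 °C to rt
Reagents that add atoms: tert-butyl hydroperoxide, CC(C)(C)OO (terminal oxidant; the oxygen is passed on by catalytic SeO2, O=[Se]=O)
Why: SeO2/t-BuOOH allylic oxidation of the only remaining alkene is expected at the (E)-methyl group, which fixes the 7E geometry of the target because the oxidised carbon becomes C9.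

Step 9
Reactants: 11 (2S,3S,6E)-8-hydroxy-2,3-epoxygeranyl tert-butyldimethylsilyl ether
Product: 12 (2S,3S,6E)-8-oxo-2,3-epoxygeranyl tert-butyldimethylsilyl ether
Conditions: MnO2, CH2Cl2, rt
Reagents that add atoms: none
Why: MnO2 oxidises the allylic alcohol selectively to the (E)-enal (allylic oxidation) without touching the oxirane or the silyl ether.

Step 10
Reactants: 7 (3R,6E)-8-(tert-butyldimethylsilyloxy)-1-iodo-3,7-dimethyloct-6-en-3-yl acetate; 12 (2S,3S,6E)-8-oxo-2,3-epoxygeranyl tert-butyldimethylsilyl ether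
Product: 14 (3S,4S,7E,9R,12R,1(15)E)-12-acetoxy-2,16-bis(tert-butyldimethylsilyloxy)-3,4-epoxy-1,2-secocembra-1(15),7-dien-9-ol, via dialkylzinc reagent 13 (not isolated)
Conditions: 7 (2.5 equiv), Et2Zn, CuI (cat.), 50 °C, then volatiles removed in vacuo; 12, Ti(OiPr)4, (1S,2S)-1,2-bis(trifluoromethanesulfonamido)cyclohexane (cat.), toluene, −20 °C
Reagents that add atoms: diethylzinc, CC[Zn]CC (its zinc is present in 13 only)
Why: Copper-catalysed iodine–zinc exchange gives a dialkylzinc that tolerates acetate, silyl ether and oxirane, and its titanium/bis(triflamide)-catalysed asymmetric 1,2-addition to the α-methyl enal forms the C9–C10 bond under catalyst control, the (1S,2S)-ligand being chosen to direct the alkyl group to the Re face of the aldehyde (the (1R,2R)-ligand is known to favour the Si face) and so to give the (9R)-carbinol.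

Step 11
Reactants: 14 (3S,4S,7E,9R,12R,1(15)E)-12-acetoxy-2,16-bis(tert-butyldimethylsilyloxy)-3,4-epoxy-1,2-secocembra-1(15),7-dien-9-ol
Product: 15 (3S,4S,7E,9R,12R,1(15)E)-2,9,16-tris(tert-butyldimethylsilyloxy)-3,4-epoxy-1,2-secocembra-1(15),7-dien-12-yl acetate
Conditions: TBSCl, imidazole, DMAP (cat.), DMF, rt
Reagents that add atoms: tert-butyldimethylsilyl chloride, CC(C)(C)[Si](C)(C)Cl
Why: Silylation of the secondary allylic alcohol under imidazole catalysis is mild enough for the oxirane and gives a hindered secondary silyl ether that can outlast the two primary ones.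

Step 12
Reactants: 15 (3S,4S,7E,9R,12R,1(15)E)-2,9,16-tris(tert-butyldimethylsilyloxy)-3,4-epoxy-1,2-secocembra-1(15),7-dien-12-yl acetate
Product: 16 (3S,4S,7E,9R,12R,1(15)E)-12-acetoxy-9-(tert-butyldimethylsilyloxy)-3,4-epoxy-1,2-secocembra-1(15),7-diene-2,16-diol
Conditions: HF·pyridine, pyridine, THF, 0 °C
Reagents that add atoms: none
Why: Buffered HF·pyridine should cleave the unhindered primary TBS ethers much faster than the secondary allylic one flanked by the methyl-bearing alkene (sterically differentiated desilylation), and the buffer protects oxirane and acetate.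

Step 13
Reactants: 16 (3S,4S,7E,9R,12R,1(15)E)-12-acetoxy-9-(tert-butyldimethylsilyloxy)-3,4-epoxy-1,2-secocembra-1(15),7-diene-2,16-diol
Product: 17 (3S,4S,7E,9R,12R,1(15)E)-12-acetoxy-16-bromo-9-(tert-butyldimethylsilyloxy)-3,4-epoxy-1,2-secocembra-1(15),7-dien-2-ol
Conditions: NBS, Me2S, CH2Cl2, −20 to 0 °C
Reagents that add atoms: N-bromosuccinimide, O=C1CCC(=O)N1Br
Why: In the Corey–Kim halogenation only the allylic alkoxysulfonium ion is displaced by bromide (SN2), while that of the saturated epoxy carbinol returns the alcohol on work-up, so the reaction should differentiate the two primary hydroxyls without protecting groups and keep the (E)-geometry.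

Step 14
Reactants: 17 (3S,4S,7E,9R,12R,1(15)E)-12-acetoxy-16-bromo-9-(tert-butyldimethylsilyloxy)-3,4-epoxy-1,2-secocembra-1(15),7-dien-2-ol
Product: 18 (3R,4S,7E,9R,12R,1(15)E)-12-acetoxy-16-bromo-9-(tert-butyldimethylsilyloxy)-3,4-epoxy-1,2-secocembra-1(15),7-dien-2-al
Conditions: Dess–Martin periodinane, pyridine, CH2Cl2, 0 °C to rt
Reagents that add atoms: none
Why: Dess–Martin oxidation under pyridine buffer converts the epoxy alcohol to the α,β-epoxy aldehyde without acid or base strong enough to open the oxirane or displace the allylic bromide.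

Step 15
Reactants: 18 (3R,4S,7E,9R,12R,1(15)E)-12-acetoxy-16-bromo-9-(tert-butyldimethylsilyloxy)-3,4-epoxy-1,2-secocembra-1(15),7-dien-2-al
Product: 20 (3S,4S,7E,9R,12R)-12-acetoxy-9-(tert-butyldimethylsilyloxy)-3,4-epoxycembra-7,15-dien-2-ol as a mixture of C1/C2 epimers, via allylchromium(III) species 19 (not isolated)
Conditions: CrCl2 (10 equiv), degassed THF, rt; 18 added by syringe pump (final concentration about 1 mM)
Reagents that add atoms: chromium(II) chloride, Cl[Cr]Cl (its chromium and chlorine are present in 19 only)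
Why: Two Cr(II) ions reduce the allylic C16–Br bond by successive single-electron transfers to the σ-allylchromium(III) species 19, which adds to the formyl carbon C2 through a six-membered chair transition state with allylic transposition (SE2′), so that C1 becomes bonded to C2 and the double bond moves to C15=C16 (isopropenyl). The closest known reaction type is the intramolecular Nozaki–Hiyama allylation, which has close precedent for closing 14-membered cembranoid rings onto α,β-epoxy aldehydes. The one ring closed is the 14-membered carbocycle C1–C14, formed by 14-exo-trig attack on the aldehyde (carbonyl oxygen exocyclic) with the allyl unit reacting at its γ-terminus, while the oxirane is already in place and is not touched. The two new stereocentres C1 and C2 are governed by the chair transition state of the (E)-allylchromium (1,2-anti expected) and by the adjacent oxirane (Felkin-type facial bias), but neither matters because C2 is oxidised in step 16 and C1 becomes sp2 in step 17, so all diastereomers converge. The selectivities needed are reduction of the allylic bromide in preference to the epoxy aldehyde, acetate and silyl ether, γ-regioselectivity, and cyclisation over oligomerisation; the first two are inherent to allylchromium reagents, and the last is secured by slow addition at high dilution together with the two (E)-trisubstituted alkenes and the trans-oxirane, which limit the conformational freedom of the chain.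

Step 16
Reactants: 20 (3S,4S,7E,9R,12R)-12-acetoxy-9-(tert-butyldimethylsilyloxy)-3,4-epoxycembra-7,15-dien-2-ol (C1/C2 epimers)
Product: 21 (3R,4S,7E,9R,12R)-12-acetoxy-9-(tert-butyldimethylsilyloxy)-3,4-epoxycembra-7,15-dien-2-one (C1 epimers)
Conditions: Dess–Martin periodinane, pyridine, CH2Cl2, rt
Reagents that add atoms: none
Why: Dess–Martin oxidation turns every C2 epimer into the same ketone, which removes the C2 stereocentre and makes the C1 hydrogen acidic for the next step.

Step 17
Reactants: 21 (3R,4S,7E,9R,12R)-12-acetoxy-9-(tert-butyldimethylsilyloxy)-3,4-epoxycembra-7,15-dien-2-one (C1 epimers)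
Product: 22 (3R,4S,7E,9R,12R)-12-acetoxy-9-(tert-butyldimethylsilyloxy)-3,4-epoxycembra-1(15),7-dien-2-one
Conditions: DBU (cat.), CH2Cl2, rt
Reagents that add atoms: none
Why: DBU deprotonates C1 to the extended enolate and reprotonation at C16 moves the alkene into conjugation (base-mediated β,γ to α,β isomerisation toward the tetrasubstituted enone), which merges the C1 epimers, while the oxirane hydrogen at C3 is not acidic because of ring strain, so C3 is not epimerised.

Step 18
Reactants: 22 (3R,4S,7E,9R,12R)-12-acetoxy-9-(tert-butyldimethylsilyloxy)-3,4-epoxycembra-1(15),7-dien-2-one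
Product: 23 (3R,4S,7E,9R,12R)-12-acetoxy-3,4-epoxy-9-hydroxycembra-1(15),7-dien-2-one (target)
Conditions: HF·pyridine, pyridine, THF, 0 °C to rt
Reagents that add atoms: none
Why: Fluoride-mediated cleavage of the last silyl ether with buffered HF·pyridine frees the C9 hydroxyl under conditions expected to be too mild for acetyl migration, oxirane opening or deconjugation.

**Compound list**

1 | (R)-(−)-linalool, (3R)-3,7-dimethylocta-1,6-dien-3-ol | C=C[C@@](O)(C)CCC=C(C)C | starting material
2 | (R)-linalyl acetate | C=C[C@@](OC(C)=O)(C)CCC=C(C)C | intermediate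
3 | (2E,6R)-6-acetoxy-2,6-dimethylocta-2,7-dien-1-ol | C=C[C@@](OC(C)=O)(C)CC/C=C(\C)CO | intermediate
4 | (3R,6E)-8-(tert-butyldimethylsilyloxy)-3,7-dimethylocta-1,6-dien-3-yl acetate | C=C[C@@](OC(C)=O)(C)CC/C=C(\C)CO[Si](C)(C)C(C)(C)C | intermediate
5 | B-alkyl-9-BBN adduct of 4 (boron on the former terminal vinyl carbon, C10) | C1CCC2CCCC1B2CC[C@@](OC(C)=O)(C)CC/C=C(\C)CO[Si](C)(C)C(C)(C)C | intermediate
6 | (3R,6E)-8-(tert-butyldimethylsilyloxy)-1-hydroxy-3,7-dimethyloct-6-en-3-yl acetate | OCC[C@@](OC(C)=O)(C)CC/C=C(\C)CO[Si](C)(C)C(C)(C)C | intermediate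
7 | (3R,6E)-8-(tert-butyldimethylsilyloxy)-1-iodo-3,7-dimethyloct-6-en-3-yl acetate | ICC[C@@](OC(C)=O)(C)CC/C=C(\C)CO[Si](C)(C)C(C)(C)C | intermediate
8 | geraniol, (2E)-3,7-dimethylocta-2,6-dien-1-ol | OC/C=C(\C)CCC=C(C)C | starting material
9 | (2S,3S)-2,3-epoxygeraniol | OC[C@@H]1O[C@@]1(C)CCC=C(C)C | intermediate
10 | (2S,3S)-2,3-epoxygeranyl tert-butyldimethylsilyl ether | CC(C)(C)[Si](C)(C)OC[C@@H]1O[C@@]1(C)CCC=C(C)C | intermediate
11 | (2S,3S,6E)-8-hydroxy-2,3-epoxygeranyl tert-butyldimethylsilyl ether | CC(C)(C)[Si](C)(C)OC[C@@H]1O[C@@]1(C)CC/C=C(\C)CO | intermediate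
12 | (2S,3S,6E)-8-oxo-2,3-epoxygeranyl tert-butyldimethylsilyl ether ((E)-enal) | CC(C)(C)[Si](C)(C)OC[C@@H]1O[C@@]1(C)CC/C=C(\C)C=O | intermediate
13 | bis[(3R,6E)-3-acetoxy-8-(tert-butyldimethylsilyloxy)-3,7-dimethyloct-6-en-1-yl]zinc | C(C[C@@](OC(C)=O)(C)CC/C=C(\C)CO[Si](C)(C)C(C)(C)C)[Zn]CC[C@@](OC(C)=O)(C)CC/C=C(\C)CO[Si](C)(C)C(C)(C)C | intermediate
14 | (3S,4S,7E,9R,12R,1(15)E)-12-acetoxy-2,16-bis(TBS-oxy)-3,4-epoxy-1,2-secocembra-1(15),7-dien-9-ol | CC(C)(C)[Si](C)(C)OC[C@@H]1O[C@@]1(C)CC/C=C(\C)[C@H](O)CC[C@@](OC(C)=O)(C)CC/C=C(\C)CO[Si](C)(C)C(C)(C)C | intermediate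
15 | 9-O-TBS ether of 14 (tris-TBS ether) | CC(C)(C)[Si](C)(C)OC[C@@H]1O[C@@]1(C)CC/C=C(\C)[C@H](O[Si](C)(C)C(C)(C)C)CC[C@@](OC(C)=O)(C)CC/C=C(\C)CO[Si](C)(C)C(C)(C)C | intermediate
16 | (3S,4S,7E,9R,12R,1(15)E)-12-acetoxy-9-(TBS-oxy)-3,4-epoxy-1,2-secocembra-1(15),7-diene-2,16-diol | OC[C@@H]1O[C@@]1(C)CC/C=C(\C)[C@H](O[Si](C)(C)C(C)(C)C)CC[C@@](OC(C)=O)(C)CC/C=C(\C)CO | intermediate
17 | 16-bromo-16-deoxy derivative of 16 ((E)-allylic bromide, free C2 hydroxyl) | OC[C@@H]1O[C@@]1(C)CC/C=C(\C)[C@H](O[Si](C)(C)C(C)(C)C)CC[C@@](OC(C)=O)(C)CC/C=C(\C)CBr | intermediate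
18 | (3R,4S)-epoxy aldehyde from 17 (C2 = CHO, C16 = CH2Br) | O=C[C@@H]1O[C@@]1(C)CC/C=C(\C)[C@H](O[Si](C)(C)C(C)(C)C)CC[C@@](OC(C)=O)(C)CC/C=C(\C)CBr | intermediate
19 | allylchromium(III) dichloride from 18 (chromium on C16) | O=C[C@@H]1O[C@@]1(C)CC/C=C(\C)[C@H](O[Si](C)(C)C(C)(C)C)CC[C@@](OC(C)=O)(C)CC/C=C(\C)C[Cr](Cl)Cl | intermediate
20 | (3S,4S,7E,9R,12R)-12-acetoxy-9-(TBS-oxy)-3,4-epoxycembra-7,15-dien-2-ol, mixture of C1/C2 epimers | CC(=O)O[C@]1(C)CCC(C(C)=C)C(O)[C@@H]2O[C@@]2(C)CC/C=C(\C)[C@H](O[Si](C)(C)C(C)(C)C)CC1 | intermediate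
21 | (3R,4S,7E,9R,12R)-12-acetoxy-9-(TBS-oxy)-3,4-epoxycembra-7,15-dien-2-one, C1 epimers | CC(=O)O[C@]1(C)CCC(C(C)=C)C(=O)[C@@H]2O[C@@]2(C)CC/C=C(\C)[C@H](O[Si](C)(C)C(C)(C)C)CC1 | intermediate
22 | (3R,4S,7E,9R,12R)-12-acetoxy-9-(TBS-oxy)-3,4-epoxycembra-1(15),7-dien-2-one | CC(=O)O[C@]1(C)CCC(=C(C)C)C(=O)[C@@H]2O[C@@]2(C)CC/C=C(\C)[C@H](O[Si](C)(C)C(C)(C)C)CC1 | intermediate
23 | (3R,4S,7E,9R,12R)-12-acetoxy-3,4-epoxy-9-hydroxycembra-1(15),7-dien-2-one | CC(=O)O[C@]1(C)CCC(=C(C)C)C(=O)[C@@H]2O[C@@]2(C)CC/C=C(\C)[C@H](O)CC1 | target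

**Step count and risks**

Total steps: 18. Longest linear sequence: 14 steps (steps 1–5 and 10–18); the geraniol branch (steps 6–9) joins at step 10.

Steps most likely to fail:

1. Step 15 (ring closure). What may go wrong: intermolecular allylation (oligomerisation) may outrun ring closure, or Cr(II) may reduce the epoxy aldehyde or couple the allylic bromide before cyclisation. The fallback uses a preformed nucleophile and no reducing metal. It sets out from 17: palladium-catalysed borylation of the allylic bromide (B2pin2, Pd2(dba)3 cat., KOAc, toluene, 50 °C) should give the (E)-allylboronate epoxy alcohol F1. Dess–Martin oxidation at 0 °C should give the epoxy aldehyde allylboronate F2, which is not isolated. Its cold solution is run slowly into warm toluene, so that thermal intramolecular allylboration (closed chair transition state, same γ-regiochemistry, same C1–C2 bond) gives the macrocyclic borate ester F3. Work-up with aqueous triethanolamine hydrolyses F3 to 20, where the route is rejoined at step 16.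

2. Step 10 (fragment union and C9). What may go wrong: incomplete iodine–zinc exchange, sluggish transfer of the bulky functionalised alkyl group, or insufficient facial selectivity at the enal. The fallback makes the C–C bond by acylation and sets the stereocentre by ketone reduction. From 12, Pinnick oxidation (NaClO2, NaH2PO4, 2-methyl-2-butene, t-BuOH/H2O) should give the (E)-enoic acid F4, which EtSH/DCC/DMAP converts into the S-ethyl thioester F5. From 7, direct zinc insertion (Zn, LiCl, THF) should give the alkylzinc iodide F6. Fukuyama coupling of F5 with F6 (PdCl2(PPh3)2 cat., toluene/THF, rt) should give the 9-oxo enone F7 and consumes only one equivalent of the linalool fragment. Corey–Bakshi–Shibata reduction with the (S)-oxazaborolidine and catecholborane, in which the α-methylalkenyl group acts as the large substituent, should then give the (9R)-alcohol 14, where the route is rejoined at step 11.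

3. Step 17 (conjugation). What may go wrong: the base-mediated equilibrium may stop short of full conjugation because of allylic strain in the tetrasubstituted enone, or the extended enolate may start degradation of the epoxy ketone. The fallback uses a radical pathway instead of an enolate. It sets out from 21: cobalt-salen-catalysed hydrogen-atom-transfer isomerisation (Co(salen)Cl-type catalyst, PhSiH3 cat., benzene, rt) adds a hydrogen atom to C16 and removes one from C1, moving the isopropenyl alkene one position into the tetrasubstituted conjugated position under kinetic control. This should give 22 directly, where the route is rejoined at step 18; this fallback makes no new compound (entry F0).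

Further compounds
F1 | step 15 | 16-(pinacolboryl) analogue of 17, (E)-allylboronate with free C2 hydroxyl | OC[C@@H]1O[C@@]1(C)CC/C=C(\C)[C@H](O[Si](C)(C)C(C)(C)C)CC[C@@](OC(C)=O)(C)CC/C=C(\C)CB2OC(C)(C)C(C)(C)O2
F2 | step 15 | epoxy aldehyde allylboronate (C2 = CHO, C16 = CH2Bpin) | O=C[C@@H]1O[C@@]1(C)CC/C=C(\C)[C@H](O[Si](C)(C)C(C)(C)C)CC[C@@](OC(C)=O)(C)CC/C=C(\C)CB2OC(C)(C)C(C)(C)O2
F3 | step 15 | 2-O-(pinacolboryl) borate ester of 20 (C1/C2 epimers) | CC(=O)O[C@]1(C)CCC(C(C)=C)C(OB3OC(C)(C)C(C)(C)O3)[C@@H]2O[C@@]2(C)CC/C=C(\C)[C@H](O[Si](C)(C)C(C)(C)C)CC1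
F4 | step 10 | (2S,3S,6E)-1-(TBS-oxy)-2,3-epoxy-3,7-dimethyloct-6-en-8-oic acid | CC(C)(C)[Si](C)(C)OC[C@@H]1O[C@@]1(C)CC/C=C(\C)C(=O)O
F5 | step 10 | S-ethyl thioester of F4 | CC(C)(C)[Si](C)(C)OC[C@@H]1O[C@@]1(C)CC/C=C(\C)C(=O)SCC
F6 | step 10 | [(3R,6E)-3-acetoxy-8-(TBS-oxy)-3,7-dimethyloct-6-en-1-yl]zinc iodide | I[Zn]CC[C@@](OC(C)=O)(C)CC/C=C(\C)CO[Si](C)(C)C(C)(C)C
F7 | step 10 | 9-oxo analogue of 14 ((7E)-enone) | CC(C)(C)[Si](C)(C)OC[C@@H]1O[C@@]1(C)CC/C=C(\C)C(=O)CC[C@@](OC(C)=O)(C)CC/C=C(\C)CO[Si](C)(C)C(C)(C)C
F0 | step 17 | none | none
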